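**Retrosynthetic overview**
1. C7–CH3 is made last: MeMgBr adds to enone 20, steered by the ring B C4 alkoxide.
2. C8=C9 comes from an aldol condensation of ring B methyl ketone 8 with ring A aldehyde 16.
3. Ring A (C10–C15 bond and C14–Br) comes from an electrochemical bromonium 6-endo carbocyclisation of β-keto ester 12, followed by C11 methylenation; the ester carbon becomes C9.
4. Ring B is bought as (S)-limonene: C4–OH by trans-diaxial epoxide hydrolysis, C3–Br by SN2 inversion through a cyclic sulfite, the acetyl group by ozonolysis.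
5. Ring order: ring B is bought, ring A is the only ring formed (step 5), and the two are joined in step 8.

Assumption: the SMILES is taken as drawn (syn bromohydrin in ring B, 7S carbinol); locants are ring B C1–C6 (C3–Br, C4–OH), carbinol C7, alkene C8=C9, ring A C10–C15 (C11 methylidene, C14–Br, C15 gem-dimethyl).

**Route**

Step 1
Reactants: 1 (S)-(−)-limonene
Product: 3 (1R,2R,4S)-1-methyl-4-(prop-1-en-2-yl)cyclohexane-1,2-diol, via limonene 1,2-oxide 2 (not isolated)
Conditions: mCPBA (1.0 equiv), CH2Cl2, 0 °C; then 5% aq H2SO4, THF, 0 °C to rt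
Reagents that add atoms: meta-chloroperbenzoic acid, OOC(=O)c1cccc(Cl)c1; water, O
Why: Prilezhaev epoxidation takes the more electron-rich ring alkene, and acid hydrolysis opens both epoxide diastereomers trans-diaxially (Fürst–Plattner rule) to the same diol, so the C4 hydroxyl (axial, cis to the side chain) and the C3 hydroxyl (axial, trans) are set by the bought C1 stereocentre.

Step 2
Reactants: 3 (1R,2R,4S)-1-methyl-4-(prop-1-en-2-yl)cyclohexane-1,2-diol
Product: 6 (1R,2S,4S)-2-bromo-1-methyl-4-(prop-1-en-2-yl)cyclohexan-1-ol, via cyclic sulfite 4 (not isolated), via lithium bromoalkyl sulfite 5 (not isolated)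
Conditions: SOCl2, Et3N, CH2Cl2, 0 °C; then LiBr, DMF, 80 °C; 1 M HCl, 0 °C
Reagents that add atoms: lithium bromide, [Li+].[Br-]
Why: Tying the trans-diol into a strained trans-fused cyclic sulfite removes the anti-periplanar hydroxyl that would otherwise close the epoxide, so bromide opens it at the secondary carbon C3 by SN2 with inversion and acid work-up expels SO2 without touching the tertiary C4–O bond, giving the syn bromohydrin with equatorial bromine.

Step 3
Reactants: 6 (1R,2S,4S)-2-bromo-1-methyl-4-(prop-1-en-2-yl)cyclohexan-1-ol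
Product: 8 1-[(1S,3S,4R)-3-bromo-4-hydroxy-4-methylcyclohexyl]ethan-1-one, via ozonide 7 (not isolated)
Conditions: O3, CH2Cl2, −78 °C; then Me2S, −78 °C to rt
Reagents that add atoms: ozone, [O-][O+]=O
Why: Ozonolysis with reductive work-up cleaves the only alkene (isopropenyl) to the methyl ketone and touches no stereocentre.

Step 4
Reactants: 9 methyl acetoacetate; 10 prenyl bromide (1-bromo-3-methylbut-2-ene)
Product: 12 methyl 7-methyl-3-oxooct-6-enoate, via acetoacetate dianion 11 (not isolated)
Conditions: NaH, THF, 0 °C; n-BuLi, 0 °C; then 10, 0 °C to rt; aq HCl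
Reagents that add atoms: none
Why: Huckin–Weiler dianion alkylation, in which the more basic terminal carbanion is alkylated by the allylic bromide at the γ-carbon only; no stereocentre is formed.

Step 5
Reactants: 12 methyl 7-methyl-3-oxooct-6-enoate
Product: 13 rac-methyl (1S,3S)-3-bromo-2,2-dimethyl-6-oxocyclohexane-1-carboxylate
Conditions: undivided cell, graphite anode, Pt cathode, Et4NBr (1.5 equiv), AcOH (2 equiv), HFIP/CH2Cl2 4:1, 8 mA cm−2, 2.2 F mol−1, 0 °C
Reagents that add atoms: tetraethylammonium bromide, CC[N+](CC)(CC)CC.[Br-]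
Why: Proposed new method: anodic oxidation of bromide in hexafluoroisopropanol gives an electrophilic bromine species that forms the bromonium ion of the trisubstituted alkene, whose tertiary terminus is captured 6-endo by the enol carbon of the β-keto ester (C10–C15 bond, ring A) with anti addition placing C14–Br equatorial, while the epimerisable C10 settles cis (diequatorial) in the acidic medium, any α-bromo keto ester gives its bromine back under the acid formed, and hydrogen evolves at the cathode; the product is racemic with its relative configuration fixed, and the closest known reactions are the SnCl4-initiated cyclisation of this same keto ester, bromonium polyene cyclisations with bromosulfonium reagents or N-bromo amides in hexafluoroisopropanol, and anodic bromolactonisation of alkenes.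

Step 6
Reactants: 13 rac-methyl (1S,3S)-3-bromo-2,2-dimethyl-6-oxocyclohexane-1-carboxylate
Product: 14 rac-methyl (1R,3S)-3-bromo-2,2-dimethyl-6-methylidenecyclohexane-1-carboxylate
Conditions: CH2Br2, Zn, TiCl4, THF, −40 to 5 °C (reagent pre-formed); then 13, CH2Cl2, rt
Reagents that add atoms: dibromomethane, BrCBr
Why: Takai–Lombardo methylenation with a non-basic reagent converts the hindered, enolisable ketone in the presence of the ester and avoids the enolate a Wittig ylide would form (which could displace the 1,3-related bromide), so C10 and C14 are unchanged.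

Step 7
Reactants: 14 rac-methyl (1R,3S)-3-bromo-2,2-dimethyl-6-methylidenecyclohexane-1-carboxylate
Product: 16 rac-(1R,3S)-3-bromo-2,2-dimethyl-6-methylidenecyclohexane-1-carbaldehyde, via aluminium hemiacetal 15 (not isolated)
Conditions: iBu2AlH (1.1 equiv), CH2Cl2, −78 °C; MeOH, then aq potassium sodium tartrate (KNaC4H4O6)
Reagents that add atoms: none
Why: Partial ester reduction at −78 °C stops at the tetrahedral aluminium hemiacetal, which releases the aldehyde on work-up; the aldehyde is used at once because C10 is epimerisable and the exocyclic alkene can move into conjugation.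

Step 8
Reactants: 8 1-[(1S,3S,4R)-3-bromo-4-hydroxy-4-methylcyclohexyl]ethan-1-one; 16 rac-(1R,3S)-3-bromo-2,2-dimethyl-6-methylidenecyclohexane-1-carbaldehyde
Product: 20 (2E)-3-[(1R,3S)-3-bromo-2,2-dimethyl-6-methylidenecyclohexyl]-1-[(1S,3S,4R)-3-bromo-4-hydroxy-4-methylcyclohexyl]prop-2-en-1-one, via dilithium alkoxide enolate 17 (not isolated), via aldol adduct 18 (not isolated), via aldol mesylate 19 (not isolated)
Conditions: LiN(iPr)2 (2.2 equiv), THF, −78 °C; 16 (1.1 equiv); AcOH; then MsCl, Et3N, CH2Cl2, 0 °C to rt; SiO2 chromatography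
Reagents that add atoms: none
Why: Kinetic deprotonation of the methyl group of 8 and aldol addition to the aldehyde, then mesylation of the secondary aldol hydroxyl and E1cB elimination, give the (E)-enone; aldehyde 16 is racemic and the ring B stereocentres are too remote to tell its antipodes apart, so the (1S,3R) antipode reacts at the same rate and gives the ring A antipodal diastereomer of 20 in about equal amount, which is removed by chromatography on silica, and only 20 is carried on.

Step 9
Reactants: 20 (2E)-3-[(1R,3S)-3-bromo-2,2-dimethyl-6-methylidenecyclohexyl]-1-[(1S,3S,4R)-3-bromo-4-hydroxy-4-methylcyclohexyl]prop-2-en-1-one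
Product: 23 (2S,3E)-4-[(1R,3S)-3-bromo-2,2-dimethyl-6-methylidenecyclohexyl]-2-[(1S,3S,4R)-3-bromo-4-hydroxy-4-methylcyclohexyl]but-3-en-2-ol (target), via enone bromomagnesium alkoxide 21 (not isolated), via bis(bromomagnesium) dialkoxide 22 (not isolated)
Conditions: MeMgBr (3.5 equiv), CH2Cl2/Et2O, −78 to −40 °C; aq NH4Cl
Reagents that add atoms: methylmagnesium bromide, C[Mg]Br
Why: 1,2-Addition of the Grignard reagent (chelation-controlled), in which the first equivalent makes the C4 bromomagnesium alkoxide that can bridge to the C7 carbonyl only through a twist-boat, where the cis C3–Br shields the carbonyl face on its side, so methyl is delivered from the C5/C6 side and C7 is set as (S) by the bought ring B stereocentres; this facial model is a prediction without direct precedent.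

**Compound list**
1 | (S)-(−)-limonene | CC(=C)[C@H]1CCC(C)=CC1 | starting material
2 | (4S)-limonene 1,2-oxide (cis/trans mixture) | CC(=C)[C@H]1CCC2(C)OC2C1 | intermediate
3 | (1R,2R,4S)-1-methyl-4-(prop-1-en-2-yl)cyclohexane-1,2-diol | CC(=C)[C@H]1CC[C@@](C)(O)[C@H](O)C1 | intermediate
4 | trans-fused cyclic sulfite of 3 | CC(=C)[C@H]1CC[C@@]2(C)OS(=O)O[C@@H]2C1 | intermediate
5 | lithium (1R,2S,4S)-2-bromo-1-methyl-4-(prop-1-en-2-yl)cyclohexyl sulfite | [Li+].CC(=C)[C@H]1CC[C@@](C)(OS(=O)[O-])[C@@H](Br)C1 | intermediate
6 | (1R,2S,4S)-2-bromo-1-methyl-4-(prop-1-en-2-yl)cyclohexan-1-ol | CC(=C)[C@H]1CC[C@@](C)(O)[C@@H](Br)C1 | intermediate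
7 | ozonide (1,2,4-trioxolane) of 6 | CC1(OCOO1)[C@H]1CC[C@@](C)(O)[C@@H](Br)C1 | intermediate
8 | 1-[(1S,3S,4R)-3-bromo-4-hydroxy-4-methylcyclohexyl]ethan-1-one | CC(=O)[C@H]1CC[C@@](C)(O)[C@@H](Br)C1 | intermediate
9 | methyl acetoacetate | COC(=O)CC(C)=O | starting material
10 | prenyl bromide (1-bromo-3-methylbut-2-ene) | CC(C)=CCBr | starting material
11 | sodium lithium dianion of methyl acetoacetate | [Na+].[Li+].C=C([O-])C=C([O-])OC | intermediate
12 | methyl 7-methyl-3-oxooct-6-enoate | COC(=O)CC(=O)CCC=C(C)C | intermediate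
13 | rac-methyl (1S,3S)-3-bromo-2,2-dimethyl-6-oxocyclohexane-1-carboxylate (enantiomer shown leads to the target) | O=C1CC[C@H](Br)C(C)(C)[C@@H]1C(=O)OC | intermediate
14 | rac-methyl (1R,3S)-3-bromo-2,2-dimethyl-6-methylidenecyclohexane-1-carboxylate | C=C1CC[C@H](Br)C(C)(C)[C@@H]1C(=O)OC | intermediate
15 | diisobutylaluminium hemiacetal of 14 | C=C1CC[C@H](Br)C(C)(C)[C@@H]1C(OC)O[Al](CC(C)C)CC(C)C | intermediate
16 | rac-(1R,3S)-3-bromo-2,2-dimethyl-6-methylidenecyclohexane-1-carbaldehyde | C=C1CC[C@H](Br)C(C)(C)[C@@H]1C=O | intermediate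
17 | dilithium alkoxide enolate of 8 | [Li+].[Li+].C=C([O-])[C@H]1CC[C@@](C)([O-])[C@@H](Br)C1 | intermediate
18 | aldol adduct (β-hydroxy ketone, C9 epimers) | C=C1CC[C@H](Br)C(C)(C)[C@@H]1C(O)CC(=O)[C@H]1CC[C@@](C)(O)[C@@H](Br)C1 | intermediate
19 | mesylate of 18 | C=C1CC[C@H](Br)C(C)(C)[C@@H]1C(OS(C)(=O)=O)CC(=O)[C@H]1CC[C@@](C)(O)[C@@H](Br)C1 | intermediate
20 | (2E)-3-[(1R,3S)-3-bromo-2,2-dimethyl-6-methylidenecyclohexyl]-1-[(1S,3S,4R)-3-bromo-4-hydroxy-4-methylcyclohexyl]prop-2-en-1-one | C=C1CC[C@H](Br)C(C)(C)[C@@H]1/C=C/C(=O)[C@H]1CC[C@@](C)(O)[C@@H](Br)C1 | intermediate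
21 | C4 bromomagnesium alkoxide of 20 | C=C1CC[C@H](Br)C(C)(C)[C@@H]1/C=C/C(=O)[C@H]1CC[C@@](C)(O[Mg]Br)[C@@H](Br)C1 | intermediate
22 | bis(bromomagnesium) dialkoxide of 23 | C=C1CC[C@H](Br)C(C)(C)[C@@H]1/C=C/[C@@](C)(O[Mg]Br)[C@H]1CC[C@@](C)(O[Mg]Br)[C@@H](Br)C1 | intermediate
23 | (2S,3E)-4-[(1R,3S)-3-bromo-2,2-dimethyl-6-methylidenecyclohexyl]-2-[(1S,3S,4R)-3-bromo-4-hydroxy-4-methylcyclohexyl]but-3-en-2-ol | C=C1CC[C@H](Br)C(C)(C)[C@@H]1/C=C/[C@@](C)(O)[C@H]1CC[C@@](C)(O)[C@@H](Br)C1 | target

**Totals**
Total step count: 9. Longest linear sequence: 6 steps (steps 4 to 9); the ring B branch is steps 1 to 3 and joins at step 8.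

Stereocontrol in summary: C1 is bought in (S)-limonene, and C4, C3 and C7 are controlled from it. C10 and C14 are set cis to each other in step 5, but their absolute sense is not controlled by any bought stereocentre. The ring A antipode is removed in step 8 as the ring A antipodal diastereomer of 20, which costs about half of the material at that point.

**Three steps most likely to fail**

Step 5 (proposed new electrochemical bromocyclisation). The risks are simple α-bromination of the keto ester, O-cyclisation to a cyclic enol ether, 5-exo closure, or dibromide formation. Fallback with known chemistry: from 12, Hg(OCOCF3)2 in MeNO2 at −20 °C followed by aqueous NaCl gives the C-cyclised alkylmercury chloride rac-methyl (1S,3S)-3-(chloromercurio)-2,2-dimethyl-6-oxocyclohexane-1-carboxylate F1. Bromodemercuration with Br2/LiBr in pyridine under O2 then replaces mercury by bromine with retention, as used for other 3-bromo cyclogeranyl units, and the route is rejoined at 13.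

Step 2 (inversion at C3 through the cyclic sulfite). The risks are that the diaxial diol resists closing to the trans-fused sulfite, that bromide attacks sulfur instead of carbon, or that E2 elimination competes at 80 °C. Fallback: from 3, ozonolysis is done first to give the keto diol 1-[(1S,3R,4R)-3,4-dihydroxy-4-methylcyclohexyl]ethan-1-one F2, since the alkene would not survive the next oxidation. SOCl2/Et3N and then RuCl3 (cat.)/NaIO4 give the much more electrophilic keto diol cyclic sulfate F3. LiBr in THF at rt opens it at C3 with inversion to lithium (1R,2S,4S)-4-acetyl-2-bromo-1-methylcyclohexyl sulfate F4, and brief hydrolysis (cat. H2SO4, 1 equiv H2O, THF) comes back to the route at 8.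

Step 9 (facial selectivity at C7). The risks are that the chelate may not dominate, giving low or reversed selectivity, and that the C4 alkoxide next to the cis bromide can undergo ring contraction if the mixture warms. Fallback: from 16, Takai olefination (CrCl2, CHI3, THF) gives the vinyl iodide rac-(2R,4S)-4-bromo-2-[(E)-2-iodoethenyl]-3,3-dimethyl-1-methylidenecyclohexane F5. Exchange with t-BuLi at −78 °C gives the ring A alkenyllithium F6, which is added to 8 (hydroxyl first deprotonated with MeMgBr) and, after aq NH4Cl work-up, comes back directly at 23. The alkenyl group then enters last, which by the same chelate model gives the opposite facial outcome, so this order is used if the Grignard step favours the C7 epimer. In either order the C7 epimers and the ring A antipodal diastereomers are separable diols.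

Further compounds
F1 | step 5 | rac-methyl (1S,3S)-3-(chloromercurio)-2,2-dimethyl-6-oxocyclohexane-1-carboxylate | O=C1CC[C@H]([Hg]Cl)C(C)(C)[C@@H]1C(=O)OC
F2 | step 2 | 1-[(1S,3R,4R)-3,4-dihydroxy-4-methylcyclohexyl]ethan-1-one | CC(=O)[C@H]1CC[C@@](C)(O)[C@H](O)C1
F3 | step 2 | keto diol cyclic sulfate (trans-fused 1,3,2-dioxathiolane 2,2-dioxide) | CC(=O)[C@H]1CC[C@@]2(C)OS(=O)(=O)O[C@@H]2C1
F4 | step 2 | lithium (1R,2S,4S)-4-acetyl-2-bromo-1-methylcyclohexyl sulfate | [Li+].CC(=O)[C@H]1CC[C@@](C)(OS(=O)(=O)[O-])[C@@H](Br)C1
F5 | step 9 | rac-(2R,4S)-4-bromo-2-[(E)-2-iodoethenyl]-3,3-dimethyl-1-methylidenecyclohexane | C=C1CC[C@H](Br)C(C)(C)[C@@H]1/C=C/I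
F6 | step 9 | ring A alkenyllithium | C=C1CC[C@H](Br)C(C)(C)[C@@H]1/C=C/[Li]
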